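The readings stem from a simulated flask for an exercise, and the scatter is random.

**Leftover first.** Starting material still unreacted at the end of a stay has given no target, for target forms through the intermediate, and that leftover is the thing to count in these set-ups.

| flask | starting material | first nucleophile | second nucleophile | remark | time |
|---|---|---|---|---|---|
| midnight | 0.20 M | 0.80 M | 0.10 M | run made earlier |  |
| dawn | 0.20 M | 0.40 M | 0.10 M | run made earlier |  |
| noon | 0.20 M | 1.6 M | 0.10 M | run made earlier |  |
| ash | 0.20 M (fed, over 15.0 h) | 0.800 M | 0.100 M | a stirred flask in which starting material is dosed at a steady rate over 15.0 h without added volume, worked up at 30 h | 30 h |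
| cedar | 0.20 M | 0.800 M | 0.100 M | one stirred flow tank at steady state, fed with the mixture as stated, mean residence time 30 h |  |
| elm | 0.20 M | 0.800 M | 0.100 M | one stirred flow tank at steady state, fed with the mixture as stated, mean residence time 300 h |  |
| birch | 0.20 M | 0.800 M | 0.100 M | a closed flask charged with all of it at once and left for 30 h | 30 h |

- midnight (time / h: target / %): 2.50: 2.1; 8.00: 5.2; 15.0: 10.0; 20.0: 13.8; 30.0: 19.6
- dawn (time / h: target / %): 1.33: 0.2; 2.50: 0.6; 5.00: 1.8; 10.0: 4.3; 20.0: 8.7
- noon (time / h: target / %): 1.33: 1.1; 2.50: 1.2; 5.00: 4.0; 10.0: 9.1; 20.0: 16.9

(scatter of a reading: 0.5 percentage points)

- the stated concentrations are those of everything mixed, before any reaction; amounts are the same in each set-up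
- the numbers in the tables scatter with a standard deviation of 0.5 percentage points
- reactions considered so far: starting material -> intermediate; first nucleophile + intermediate -> target; second nucleophile + intermediate -> other capture product; intermediate -> solvolysis product; second nucleophile <-> dormant form; first nucleophile -> decomposed reagent
- the feed brings no volume worth counting
- the earlier runs were made in a closed, stirred flask

* the set-up with the highest amount of target at the outlet or at the end, in percent of the starting material put in ("none" if the first two lie within 2 percentage points) (ash / cedar / elm / birch / none)
* amount of target at the outlet or at the end, in percent of the starting material put in, ash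
* amount of target at the outlet or at the end, in percent of the starting material put in, cedar
* amount of target at the outlet or at the end, in percent of the starting material put in, elm
* amount of target at the outlet or at the end, in percent of the starting material put in, birch

**Two extremes.** With the capture share held fixed, a stay far shorter than the lifetime of starting material leaves the charge nearly whole and target climbs in a straight line. A stay of very many lifetimes leaves little starting material, and the yield then approaches the capture share. A flask's place between these extremes is its count of lifetimes, stay divided by lifetime (a Damköhler number).

**Reading the lifetime.** At 20.0 h target reads 8.7% with 0.40 M of first nucleophile and 16.9% with 1.6 M. Extrapolating the reciprocal readings to unlimited [first nucleophile], where whatever ionised is captured, gives 24.6% reacted by then. Ionisation as the rate-limiting step then has a lifetime of 70.7 h. The midnight run, at 30.0 h, gives a capture share of 56.7%.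

**The reckoning.** A batch leaves 1/exp(n) of its starting material after n lifetimes, and a tank leaves 1/(1+n). Ash, counted from its mean dosing moment, gives 15.5%. Cedar gives 16.9%. Elm counts 4.24 lifetimes and gives 45.9%, which stays below the capture share, as the tank keeps a leftover. Birch repeats midnight.

**The forecast.** It reasons that “The rate saturates with nucleophile, so slow ionisation limits it”, and it names elm, with ash 15.2%, cedar 17%, elm 45% and birch 20%. Its elm stands below this reckoning.

**The flask.** The result is elm, with ash 14.7%, cedar 16.2%, elm 40.0% and birch 19.0%.

    starting material → intermediate (k = 0.0136 h⁻¹)
    first nucleophile + intermediate → target (k = 0.603 M⁻¹ h⁻¹)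
    second nucleophile + intermediate → other capture product (k = 0.868 M⁻¹ h⁻¹)
    intermediate → solvolysis product (k = 0.254 h⁻¹)
    second nucleophile ⇌ dormant form (K = 0.690, k = 0.0175 h⁻¹)
    first nucleophile → decomposed reagent (k = 0.00145 h⁻¹)

**Elm's count.** Elm keeps 0.0394 M of starting material, 19.7% of the feed against 19.1% from 70.7 h, so the gap to the reckoned target lies in the capture share, down to 49.8%. The falling level of first nucleophile, 0.502 M in elm's tank, is a part of that drop, worth 9.1 percentage points. The largest single effect on elm's target is the turning of intermediate into solvolysis product: without that step elm gives 68.9%. Ash read at 5.0 d overtakes elm with 1.59 lifetimes: starting material stands at 21.7% against 20.4% reckoned, and target reaches 44.9%.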